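The data were generated by integration with made-up constants; noise was put on by code.

Split the loss of free monomer in this flask into two curves and find where they cross.

all flasks: pre-initiator 1.5 mol%
- beta: free monomer 0.40 M; protic impurity 0.040 M; run made earlier
- theta: free monomer 1.6 M; protic impurity 0.040 M; run made earlier
- flask: free monomer 0.80 M; protic impurity 0.0400 M; time 80 min

| run | time / min | monomer in chains / % | free monomer / % |
|---|---|---|---|
| beta | 12.0 | 0.5 | 92.6 |
| beta | 30.0 | 0.2 | 90.2 |
| beta | 60.0 | 2.0 | 87.6 |
| beta | 90.0 | 3.4 | 85.0 |
| theta | 25.0 | 1.9 | 95.1 |
| theta | 50.0 | 7.6 | 88.9 |
| theta | 80.0 | 17.9 | 78.9 |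
| theta | 90.0 | 21.5 | 75.6 |

(each reading ± 0.5 percentage points)

- the average divides the monomer in chains by the number of chains begun, living and dead together
- on the list of suspects stand: free monomer + living end -> monomer in chains + living end; free monomer + initiator -> living end + monomer in chains; monomer in chains + living end -> free monomer + living end; pre-initiator <-> initiator; free monomer -> uncatalysed product; protic impurity + free monomer -> quenched substrate
- the earlier runs do not show the number of chains; that part of a forecast is a guess

* average number of monomer units in a chain (chains begun, living or dead) at 80 min
* part of the free monomer that has reacted at 80 min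

At 90.0 min, free monomer missing and not in chains comes to 0.0464 M in beta and 0.0464 M in theta. Both readings lie near c(protic impurity), 0.0400 M. So we charge the flask a toll of 5.00% of its free monomer.

The beta reading at 12.0 min gives a pseudo-first-order half-life for the impurity. With twice the free monomer, the flask's half-life is 3.55 min. So c starts steeply, its gap to the toll halves every 3.55 min, and it bends into a shelf.

Monomer in chains starts flat. In theta it goes from 1.9% at 25.0 min to 7.6% at 50.0 min, a factor of 4.00 for doubled time, so it grows as the square of time. The readings show no level. The flask's c(free monomer) is the geometric mean of the two runs' charges, so we take the same mean of their last readings: 8.55% at 90.0 min.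

The parabola meets the toll at the crossing time, 68.8 min, which is later than the knee. At 80 min chains hold 6.76%, so we expect c near 11.8%. The chain count is a guess: if 0.5 of the 0.0120 M pre-initiator has begun chains, dp is 9.01.

The forecast stands higher on both, at dp 18 and c 13.5%, and says “Chains are a guess”.

The flask gives dp 8.74 and c 13.1%.

    free monomer + living end → monomer in chains + living end, rate k1*[living end]*[free monomer] (k = 17.7 L mol⁻¹ h⁻¹)
    free monomer + initiator → living end + monomer in chains (k = 3.87 L mol⁻¹ h⁻¹)
    monomer in chains + living end → free monomer + living end, rate k3*[living end] as long as [monomer in chains] is above zero (k = 0.915 h⁻¹)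
    pre-initiator ⇌ initiator (K = 1.69, k = 1.05 h⁻¹)
    free monomer → uncatalysed product (k = 0.00620 h⁻¹)
    protic impurity + free monomer → quenched substrate (k = 15.3 L mol⁻¹ h⁻¹)

At 80.0 min the flask holds 7.38% in chains, more than its 5.00% of quenched substrate, so it stands past the crossing at 68.8 min. A neighbouring flask is charged with 0.10 M of protic impurity in all, its other charges and its time held. Its toll is 12.5%, so the same parabola crosses at 109 min, later than 80 min, and c should be near 19.3%. That flask gives c 19.8%, with 6.60% in chains, still below its 12.5% of quenched substrate.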